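1. Amber is a slow flask: after 2.50 min it holds 25.0% product, and the question stands at 6.0 min, later than its last reading.

in all of them: starting material 0.21 M; gas phase 13 mM (held); added ligand 0.16 mM
- amber: free catalyst 0.23 mM; the very flask that is asked about, followed so far
- violet: free catalyst 0.15 mM; run made earlier
- flask: free catalyst 0.23 mM; time 6.0 min

| run | time / min | product / % | starting material / % |
|---|---|---|---|
| amber | 0.167 | 0.8 | 98.7 |
| amber | 0.333 | 3.0 | 96.6 |
| amber | 0.667 | 7.4 | 92.2 |
| amber | 1.00 | 11.4 | 88.9 |
| amber | 1.33 | 15.5 | 85.6 |
| amber | 2.00 | 21.0 | 79.0 |
| amber | 2.50 | 25.0 | 75.0 |
| violet | 0.667 | 3.9 | 95.7 |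
| violet | 1.33 | 9.8 | 90.2 |
| violet | 2.00 | 13.8 | 86.0 |
| violet | 2.50 | 17.1 | 82.9 |
| violet | 3.00 | 20.9 | 80.1 |
| violet | 4.00 | 23.2 | 75.6 |

(readings scatter by 0.5 percentage points)

- what was read earlier has a scatter of 0.5 percentage points, one standard deviation
- at the start none of the gas phase is in solution

- birch: doubling the saturation concentration of gas phase, all else as stated
- maple: doubling the amount of free catalyst, all else as stated
- larch: doubling the transfer coefficient of the gas phase, all else as stated

- product at 6.0 min, in percent of the starting material charged
- the change that raises the amount of product at 6.0 min, in percent of the starting material charged most ("none" if none brings more than 2 percentage points) (birch / maple / larch / none)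
- amount of product at 6.0 min, in percent of the starting material charged, after birch

2. The bench rule says that product at equal time goes with the catalyst charge. Amber's charge is 1.53 times violet's, and at 2.00 min amber's product is 1.52 times violet's, so the rule holds there.

3. But the rule treats c(starting material) as constant. At 2.50 min amber keeps 75.0%, and ln(1/that share) is already 1.15 times the plain fraction lost. Percentages stop being proportional about there.

4. So I treat the loss as first order in starting material, with a coefficient that may drift, and use the scaled loss S: ln(c(starting material) charged / c(starting material) now), divided by c(free catalyst) charged. At 2.00 min, S reads 1.02 /mM in amber and 1.01 /mM in violet, so I take one curve for both. Violet's reading at 4.00 min then lends amber a later point, 1.86 /mM.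

5. S gains 1.02 /mM in the first stretch and 0.840 /mM in the next, a factor of 0.819. I assume that factor repeats, which puts the scaled loss at the asked time at 2.55 /mM. Amber then holds 44.4% product, and maple gives 69.1%. No run varied the gas, so S says nothing about birch or larch. I commit to maple.

6. The forecast says 44%, maple, and 58% after birch, on the ground that “the rate is first order in catalyst”.

7. The flask gives 43.8%, with maple best at 27 percentage points, birch at 11 points, and 55.1% after birch.

    gas phase ⇌ dissolved gas, rate k1*(csat - [dissolved gas]) (kL = 0.0870 /s)
    starting material + dissolved gas + free catalyst → free catalyst + product (k = 2600 /M²/s)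
    free catalyst + added ligand ⇌ idle complex, settled at all times (K = 19000 /M)
    dissolved gas + free catalyst → spent catalyst (k = 0.610 /M/s)

The product step carries c(starting material) and c(free catalyst) each to the first power. Read back from the result, amber's S at 6.0 min is 2.51 /mM, beside my 2.55 /mM. The neighbouring flask is charged with 3.9 × 10⁻⁴ M of free catalyst, all else as in amber. My S gives it 63.1% product, and that flask holds 64.1%.

The earlier runs and the new flask stem from a simulated flask with constants of no real substance; the scatter is artificial.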